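## Structural features

The target is an achiral, fully aromatic hexamer: six benzene rings (A to F) joined in one chain by five diaryl ether oxygens, carrying fifteen phenolic hydroxyls and no carbon substituent. Ring A is a 2,4,6-trihydroxyphenyl unit. Rings B, C and E are para-dioxygenated rings whose C4 ether oxygen is flanked by hydroxyls at C3 and C5. Ring F is a 3,4,5-trihydroxyphenyl unit. Ring D is the exception, with five contiguous oxygens: aryloxy groups on the neighbouring carbons C1 (oxygen shared with ring C C4) and C6 (oxygen shared with ring E C1), hydroxyls at C3 to C5, and the only ring hydrogen at C2. There are no stereocentres and the ether axes rotate freely, so no stereochemical relationship has to be set. The free polyphenol is the fragile feature: the pyrogallol-type rings D and F oxidise readily in air and base, and the phloroglucinol-type ring A is a strong carbon nucleophile, so all oxygens should stay methylated until the last step. The real difficulty is that every ether oxygen sits on a carbon flanked by two oxygen substituents, so each C–O bond joins hindered, electron-rich partners, and the ortho-bis(aryloxy) pattern of ring D must be placed regioselectively among five oxygens. The key step exploits the adjacency of ring D C1 and C6: they map onto the two carbons of 3,4,5-trimethoxybenzyne, and the methoxy group at C5 decides which carbon receives oxygen and which receives the carbanion.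

## Logic of the disconnections

22 to 21: the fifteen O–CH3 bonds are cut last. Methyl ethers come with the commercial building blocks and tolerate organomagnesium reagents, copper catalysis, peracid and hydrogenolysis. The demand is an exhaustive ether cleavage that leaves the five diaryl ethers intact and an oxygen-free isolation.

21 to 15 and 20: the ring D C6–O bond is cut. This splits the hexamer into a tetramer and a dimer and uses the iodine that the key step leaves at C6. The demand is a copper-mediated O-arylation at an aryl iodide with two ortho oxygen substituents.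

15 to 7 and 10 (through 11, 12, 13 and 14): the ring D C1–O and C6–I bonds are cut together. Both carbons carry heteroatoms and are adjacent, so ring D reduces to a symmetrical, commercially derived phenol derivative and the whole ring A–B–C chain arrives as one nucleophile. The demand is regioselective addition of an oxygen nucleophile to the aryne and survival of the resulting arylmagnesium until iodine is added.

10 to 9 to 8: the S–O bond and then the C–I bond are cut. Both ortho positions of 8 are equivalent, so mono-iodination has only one possible regiochemical outcome. The demand is clean mono-iodination of a very electron-rich ring.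

7 to 6 to 5 and 2, then 5 to 4 to 3 and 2, then 2 to 1: the B–C and A–B ether bonds are cut at the unhindered carbon of the later ring, and the benzyl ether is removed between couplings. One bromide, 2, serves as both ring B and ring C. The demand is a copper-catalysed coupling of 2,6-dimethoxyphenols with an electron-rich bromide, twice.

20 to 19 to 18 to 16 and 17: the phenolic C–O bond of ring E is traced back to a formyl group (aryl migration to oxygen), and the E–F ether bond is cut at the unhindered ring F carbon. This gives two commercial arenes. The demand is O-arylation of a phenoxide that is both hindered and deactivated by the para formyl group.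

## Other disconnections considered

Alternative 1: Ring B itself is cut at C2–C3, C1–C6 and C3–C4 (Danheiser benzannulation).
- **Forward key step:** irradiation of the diazo ketone (Z)-4-(benzyloxy)-1-diazo-3-methoxybut-3-en-2-one A3 would trigger a Wolff rearrangement to a vinylketene. This adds to the ynol ether 2-(ethynyloxy)-1,3,5-trimethoxybenzene A2; the 4-vinylcyclobutenone opens and recloses by 6π electrocyclisation to the ring A–B phenol A1.
- **In favour:** the A–B oxygen arrives on the alkyne, so no coupling at the hindered ring A oxygen is needed. The ring B pattern follows from the polarity of the ynol ether. On these two points it is equal to or better than the chosen plan, and every elementary step is a known pericyclic process.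
- **Against:** it solves the least demanding junction of the chain and leaves ring D untouched, so the aryne step or a substitute is still required. A3 is a sensitive, multistep oxygenated diazo enone, and aryl ethynyl ethers are labile. A1 needs methylation to reach 4, so the differentiation of the ring B oxygens it provides is not used.
- **Comparison:** structurally it overlaps only with steps 1 to 3. In step economy it is clearly worse, at about six operations to 5 against three.

Alternative 2: Ring D is cut at C6–C1 (squarate ring expansion).
- **Forward key step:** thermolysis of the racemic cyclobutenone A5 (the 2,3,4-trimethoxy-4-[(E)-2-aryloxyvinyl]cyclobutenone whose aryloxy group is that of 7) would open it conrotatorily, with the C4 methoxy turning outward, to a dienylketene. This closes and enolises to the ring A–B–C–D phenol A4.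
- **In favour:** this is an established reaction class. The regiochemistry of ring D is fixed by construction and not by a selectivity argument, which is better than the chosen plan. A4 carries a free hydroxyl at D C6, so the D–E bond could be made in the favourable polarity (hindered phenol plus unhindered aryl bromide), which is better than coupling at the hindered iodide 15.
- **Against:** A5 needs a 2-aryloxyvinyl organometallic derived from 7, which is prone to β-elimination of aryloxide. It also needs addition to a squaric ester and O-methylation of a tertiary alkoxide, all carried out on the valuable trimer.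
- **Comparison:** it costs about five steps from 7 to A4 against one from 7 to 15 (plus two for 10). It is therefore mechanistically safer but longer and less convergent.

Alternative 3: Ten aryl C–O(H) bonds are traced back to formyl groups on an SNAr-assembled chain.
- **Forward key step:** mCPBA would convert the ten formyl groups of the decaaldehyde A7 into aryl formates by Baeyer–Villiger aryl migration, and K2CO3 in MeOH would cleave them to the decaphenol A6.
- **In favour:** the ether bonds come from SNAr on fluoro dialdehydes without copper, and the formyl groups activate even the hindered ring D C6 position. On C–O bond formation this is better than step 11, and it needs no new method.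
- **Against:** aryl migration needs an electron-rich ring. Here each ring carries two formyl groups and only aryloxy donors, so hydride migration to carboxylic acids would compete, and the loss compounds over ten sites. The fluoro hydroxy dialdehyde building blocks (one unsymmetrical for ring D) are not commercial. Phenoxides with two formyl groups are weak nucleophiles. A6 still holds five methyl ethers, so the BBr3 step is not avoided and must then be run on an oxidation-prone decaphenol.
- **Comparison:** equal in the oxygen pattern delivered, better in ether formation, worse in the oxidation step and in overall step count.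

Key step: step 8

Assumption: ring positions are numbered in the order of the target SMILES (ring D C1 bears the oxygen from ring C, C6 the oxygen to ring E). Compounds 1, 3, 8, 16 and 17 and all reagents are taken as commercial.

## Route

Step 1
Reactants: 1 4-bromo-2,6-dimethoxyphenol
Product: 2 2-(benzyloxy)-5-bromo-1,3-dimethoxybenzene
Conditions: BnBr, K2CO3, DMF, 25 °C
Reagents that add atoms: benzyl bromide, BrCc1ccccc1
Why: Williamson etherification of an acidic phenol; the benzyl group masks the oxygen that later becomes the nucleophile and is removable without touching methyl or diaryl ethers.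

Step 2
Reactants: 3 2,4,6-trimethoxyphenol; 2 2-(benzyloxy)-5-bromo-1,3-dimethoxybenzene
Product: 4 2-[4-(benzyloxy)-3,5-dimethoxyphenoxy]-1,3,5-trimethoxybenzene (ring A–B benzyl ether)
Conditions: CuI (10 mol %), picolinic acid (20 mol %), K3PO4, DMSO, 100 °C, Ar
Reagents that add atoms: none
Why: Ullmann-type O-arylation; the ligand system is suited to di-ortho-substituted phenols, the bromide has two free ortho positions, and exclusion of air should prevent oxidation of the electron-rich phenoxide.

Step 3
Reactants: 4 ring A–B benzyl ether
Product: 5 2,6-dimethoxy-4-(2,4,6-trimethoxyphenoxy)phenol (ring A–B phenol)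
Conditions: H2 (1 atm), 10% Pd/C, EtOAc–MeOH, 25 °C
Reagents that add atoms: none
Why: Hydrogenolysis of the benzyl ether; diaryl and methyl ethers are inert under these conditions.

Step 4
Reactants: 5 ring A–B phenol; 2 2-(benzyloxy)-5-bromo-1,3-dimethoxybenzene
Product: 6 2-{4-[4-(benzyloxy)-3,5-dimethoxyphenoxy]-3,5-dimethoxyphenoxy}-1,3,5-trimethoxybenzene (ring A–B–C benzyl ether)
Conditions: CuI (10 mol %), picolinic acid (20 mol %), K3PO4, DMSO, 100 °C, Ar
Reagents that add atoms: none
Why: Second Ullmann-type O-arylation of the same kind as step 2, with a 2,6-dimethoxyphenol of the same steric and electronic type.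

Step 5
Reactants: 6 ring A–B–C benzyl ether
Product: 7 4-[2,6-dimethoxy-4-(2,4,6-trimethoxyphenoxy)phenoxy]-2,6-dimethoxyphenol (ring A–B–C phenol, ring C 4-hydroxyl free)
Conditions: H2 (1 atm), 10% Pd/C, EtOAc–MeOH, 25 °C
Reagents that add atoms: none
Why: Hydrogenolysis as in step 3 should release the single phenol needed for the aryne coupling.

Step 6
Reactants: 8 3,4,5-trimethoxyphenol
Product: 9 2-iodo-3,4,5-trimethoxyphenol
Conditions: NIS (1.0 equiv), MeCN, 0 °C
Reagents that add atoms: N-iodosuccinimide, O=C1CCC(=O)N1I
Why: Electrophilic aromatic iodination; the two free positions are equivalent and both ortho to the hydroxyl, so one equivalent of reagent should give a single mono-iodide.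

Step 7
Reactants: 9 2-iodo-3,4,5-trimethoxyphenol
Product: 10 2-iodo-3,4,5-trimethoxyphenyl 4-chlorobenzenesulfonate
Conditions: 4-ClC6H4SO2Cl, Et3N, DMAP (cat.), CH2Cl2, 0 → 25 °C
Reagents that add atoms: 4-chlorobenzenesulfonyl chloride, O=S(=O)(Cl)c1ccc(Cl)cc1
Why: O-Sulfonylation of the phenol; the 4-chlorobenzenesulfonate is a leaving group that stays in place at −78 °C after magnesiation but is lost on warming.

Step 8
Reactants: 7 ring A–B–C phenol; 10 2-iodo-3,4,5-trimethoxyphenyl 4-chlorobenzenesulfonate
Product: 15 ring A–B–C–D iodide (2-iodo-3,4,5-trimethoxyphenyl ether of 7; iodine at ring D C6), via magnesium phenoxide 11 (not isolated), via magnesiated sulfonate 12 (not isolated), via 3,4,5-trimethoxybenzyne 13 (not isolated), via ring D arylmagnesium 14 (not isolated)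
Conditions: 7, i-PrMgCl·LiCl (1.05 equiv), THF, 0 °C; 10 (1.5 equiv), i-PrMgCl (1.5 equiv), THF, −78 °C; combine, −78 → 25 °C; I2, THF, −78 → 0 °C; aq Na2S2O3
Reagents that add atoms: iodine, II
Why: Proposed new method: iodine–magnesium exchange on 10 at −78 °C gives 12, which on warming loses chloromagnesium 4-chlorobenzenesulfonate to form aryne 13; the LiCl-solubilised magnesium phenoxide 11 adds to the strained triple bond, and the arylmagnesium 14, with no proton source in the flask, should persist until I2 converts it into the C6 iodide. The closest known reaction types are the addition of magnesium thiolates and magnesium amides to arynes generated from 2-magnesiated aryl sulfonates with electrophilic trapping of the new aryl Grignard, and the fluoride-mediated O-arylation of phenols by 2-silylaryl triflates; an oxygen nucleophile in the magnesium manifold is the untested element. No ring is closed and no stereocentre is formed. The step needs regioselectivity: the methoxy group at ring D C5 flanks the triple bond, so the nucleophile should attack the distal carbon C1 and the negative charge should develop at C6 next to the inductively withdrawing oxygen, which places oxygen at C1 and iodine at C6 as the target requires. It also needs chemoselectivity for phenoxide over carbon nucleophiles: all i-PrMgCl is consumed by the exchange before the aryne forms, and the arylmagnesiums 12 and 14 are each flanked by two ortho substituents and should add slowly. Compound 10 is used in modest excess because it is the cheaper partner, and I2 is added cold and in slight excess only, to spare the nucleophilic ring A.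

Step 9
Reactants: 16 syringaldehyde (4-hydroxy-3,5-dimethoxybenzaldehyde); 17 5-iodo-1,2,3-trimethoxybenzene
Product: 18 3,5-dimethoxy-4-(3,4,5-trimethoxyphenoxy)benzaldehyde
Conditions: CuI (10 mol %), picolinic acid (20 mol %), K3PO4, DMSO, 90 °C, Ar
Reagents that add atoms: none
Why: Ullmann-type O-arylation; the aryl iodide is unhindered and the non-enolisable aldehyde tolerates the mild phosphate base.

Step 10
Reactants: 18 3,5-dimethoxy-4-(3,4,5-trimethoxyphenoxy)benzaldehyde
Product: 20 3,5-dimethoxy-4-(3,4,5-trimethoxyphenoxy)phenol (ring E–F phenol), via aryl formate 19 (not isolated)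
Conditions: mCPBA, CH2Cl2, 0 → 25 °C; aq NaHCO3 wash; K2CO3 (cat.), MeOH, 25 °C
Reagents that add atoms: mCPBA (3-chloroperoxybenzoic acid), O=C(OO)c1cccc(Cl)c1
Why: Baeyer–Villiger (Dakin-type) oxidation; the trioxygenated aryl group migrates in preference to hydride, as for 3,4,5-trimethoxybenzaldehyde, and the aryl formate is methanolysed under mild base.

Step 11
Reactants: 15 ring A–B–C–D iodide; 20 ring E–F phenol
Product: 21 pentadeca-O-methyl ether of the target (fully methylated hexamer)
Conditions: CuI (30 mol %), picolinic acid (60 mol %), K3PO4, DMSO, 110 °C, Ar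
Reagents that add atoms: none
Why: Ullmann-type O-arylation of an unhindered, electron-rich phenol with the aryl iodide; the higher catalyst loading and temperature are chosen for the two ortho oxygen substituents of the iodide.

Step 12
Reactants: 21 pentadeca-O-methyl ether of the target
Product: 22 target hexamer (CNP0175585.0), all fifteen hydroxyls free
Conditions: BBr3 (30 equiv), CH2Cl2, −78 → 25 °C; degassed H2O, 0 °C
Reagents that add atoms: none
Why: Lewis-acid cleavage of aryl methyl ethers by BBr3 (bromide attacks the methyl group of the boron-complexed ether); diaryl ethers have no alkyl carbon to attack and should survive. Purification under argon on Sephadex LH-20 or reversed phase.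

## Compound list

1 | 4-bromo-2,6-dimethoxyphenol | COc1cc(Br)cc(OC)c1O | starting material
2 | 2-(benzyloxy)-5-bromo-1,3-dimethoxybenzene | COc1cc(Br)cc(OC)c1OCc1ccccc1 | intermediate
3 | 2,4,6-trimethoxyphenol | COc1cc(OC)c(O)c(OC)c1 | starting material
4 | 2-[4-(benzyloxy)-3,5-dimethoxyphenoxy]-1,3,5-trimethoxybenzene (ring A–B benzyl ether) | COc1cc(OC)c(Oc2cc(OC)c(OCc3ccccc3)c(OC)c2)c(OC)c1 | intermediate
5 | 2,6-dimethoxy-4-(2,4,6-trimethoxyphenoxy)phenol (ring A–B phenol) | COc1cc(OC)c(Oc2cc(OC)c(O)c(OC)c2)c(OC)c1 | intermediate
6 | 2-{4-[4-(benzyloxy)-3,5-dimethoxyphenoxy]-3,5-dimethoxyphenoxy}-1,3,5-trimethoxybenzene (ring A–B–C benzyl ether) | COc1cc(OC)c(Oc2cc(OC)c(Oc3cc(OC)c(OCc4ccccc4)c(OC)c3)c(OC)c2)c(OC)c1 | intermediate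
7 | 4-[2,6-dimethoxy-4-(2,4,6-trimethoxyphenoxy)phenoxy]-2,6-dimethoxyphenol (ring A–B–C phenol) | COc1cc(OC)c(Oc2cc(OC)c(Oc3cc(OC)c(O)c(OC)c3)c(OC)c2)c(OC)c1 | intermediate
8 | 3,4,5-trimethoxyphenol | COc1cc(O)cc(OC)c1OC | starting material
9 | 2-iodo-3,4,5-trimethoxyphenol | COc1cc(O)c(I)c(OC)c1OC | intermediate
10 | 2-iodo-3,4,5-trimethoxyphenyl 4-chlorobenzenesulfonate | COc1cc(OS(=O)(=O)c2ccc(Cl)cc2)c(I)c(OC)c1OC | intermediate
11 | chloromagnesium phenoxide of 7 | COc1cc(OC)c(Oc2cc(OC)c(Oc3cc(OC)c(O[Mg]Cl)c(OC)c3)c(OC)c2)c(OC)c1 | intermediate
12 | 2-(chloromagnesio)-3,4,5-trimethoxyphenyl 4-chlorobenzenesulfonate | COc1cc(OS(=O)(=O)c2ccc(Cl)cc2)c([Mg]Cl)c(OC)c1OC | intermediate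
13 | 3,4,5-trimethoxybenzyne | COC1=CC#CC(OC)=C1OC | intermediate
14 | ring A–B–C–D arylmagnesium chloride (magnesium at ring D C6) | COc1cc(OC)c(Oc2cc(OC)c(Oc3cc(OC)c(Oc4cc(OC)c(OC)c(OC)c4[Mg]Cl)c(OC)c3)c(OC)c2)c(OC)c1 | intermediate
15 | ring A–B–C–D iodide (2-iodo-3,4,5-trimethoxyphenyl ether of 7) | COc1cc(OC)c(Oc2cc(OC)c(Oc3cc(OC)c(Oc4cc(OC)c(OC)c(OC)c4I)c(OC)c3)c(OC)c2)c(OC)c1 | intermediate
16 | syringaldehyde (4-hydroxy-3,5-dimethoxybenzaldehyde) | COc1cc(C=O)cc(OC)c1O | starting material
17 | 5-iodo-1,2,3-trimethoxybenzene | COc1cc(I)cc(OC)c1OC | starting material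
18 | 3,5-dimethoxy-4-(3,4,5-trimethoxyphenoxy)benzaldehyde | COc1cc(Oc2c(OC)cc(C=O)cc2OC)cc(OC)c1OC | intermediate
19 | 3,5-dimethoxy-4-(3,4,5-trimethoxyphenoxy)phenyl formate | COc1cc(Oc2c(OC)cc(OC=O)cc2OC)cc(OC)c1OC | intermediate
20 | 3,5-dimethoxy-4-(3,4,5-trimethoxyphenoxy)phenol (ring E–F phenol) | COc1cc(Oc2c(OC)cc(O)cc2OC)cc(OC)c1OC | intermediate
21 | pentadeca-O-methyl ether of the target | COc1cc(OC)c(Oc2cc(OC)c(Oc3cc(OC)c(Oc4cc(OC)c(OC)c(OC)c4Oc4cc(OC)c(Oc5cc(OC)c(OC)c(OC)c5)c(OC)c4)c(OC)c3)c(OC)c2)c(OC)c1 | intermediate
22 | target hexamer CNP0175585.0 | Oc1cc(O)c(Oc2cc(O)c(Oc3cc(O)c(Oc4cc(O)c(O)c(O)c4Oc4cc(O)c(Oc5cc(O)c(O)c(O)c5)c(O)c4)c(O)c3)c(O)c2)c(O)c1 | target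

Total step count: 12. Longest linear sequence: 8 (steps 1, 2, 3, 4, 5, 8, 11, 12).

## Least certain steps

**Step 8 (key step).** The likeliest failure is insufficient nucleophilicity of the magnesium phenoxide, so that the aryne is consumed by arylmagnesium species or oligomerises. Further risks are partial loss of regiocontrol in the addition and iodination of ring A during the quench. The fallback uses known chemistry only and sets out from 7.
- Nitration of commercial 5-bromo-1,2,3-trimethoxybenzene would give 1-bromo-3,4,5-trimethoxy-2-nitrobenzene F1.
- Copper-catalysed coupling of 7 with F1 (CuI, picolinic acid, K3PO4, DMSO; the ortho nitro group accelerates the substitution) would give the ring D nitro ether F2.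
- Hydrogenation (H2, Pd/C) would give the ring D aniline F3.
- Diazotisation with NaNO2 and p-TsOH in MeCN in the presence of KI would pass through the arenediazonium tosylate F4 to the iodide (Sandmeyer-type iodination).

The fallback returns to the route at 15.

**Step 9.** The phenoxide of 16 is both flanked by two methoxy groups and deactivated by the para formyl group, so the O-arylation may stall and the aldehyde may degrade on prolonged heating. The fallback sets out from 1.
- Chan–Lam coupling with (3,4,5-trimethoxyphenyl)boronic acid (Cu(OAc)2, pyridine, air, CH2Cl2, 25 °C) leaves the aryl bromide untouched and would give 5-bromo-1,3-dimethoxy-2-(3,4,5-trimethoxyphenoxy)benzene F5.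
- Hydroxylation of the bromide (Pd2(dba)3, t-BuXPhos, KOH, dioxane–H2O, 100 °C) would give the phenol.

The fallback returns to the route at 20.

**Step 11.** Oxidative addition at the di-ortho-substituted, electron-rich iodide may be slow, and protodeiodination and reductive homocoupling may then dominate. The fallback sets out from 15 and reverses the polarity of the coupling.
- Iodine–magnesium exchange with i-PrMgCl·LiCl would regenerate 14.
- B(OMe)3 would give the ring D dimethyl boronate F6.
- NaOH and H2O2 would give the ring A–B–C–D phenol F7 (ring D C6 hydroxyl free, the same constitution as A4).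
- Coupling of F7 with the ring E–F bromide F5 (made from 1 as described under step 9), under the conditions of steps 2 and 4, joins a hindered phenol to an unhindered bromide.

The fallback returns to the route at 21.

**Step 12.** Cleavage of fifteen ethers may stop short and leave partially methylated congeners, and the free polyphenol may oxidise or be lost on aqueous isolation. The fallback sets out from 21.
- The crude product of the BBr3 reaction would be acetylated without purification (Ac2O, pyridine) to the pentadecaacetate F8, which is stable and can be purified on silica and separated from under-cleaved material.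
- Acidic methanolysis (HCl in degassed MeOH, 25 °C) would then release the polyphenol without base.

The fallback returns to the route at 22.

## Further compounds

F1 | step 8 | 1-bromo-3,4,5-trimethoxy-2-nitrobenzene | COc1cc(Br)c([N+](=O)[O-])c(OC)c1OC
F2 | step 8 | ring A–B–C–D nitro ether (nitro at ring D C6) | COc1cc(OC)c(Oc2cc(OC)c(Oc3cc(OC)c(Oc4cc(OC)c(OC)c(OC)c4[N+](=O)[O-])c(OC)c3)c(OC)c2)c(OC)c1
F3 | step 8 | ring A–B–C–D aniline (amino at ring D C6) | COc1cc(OC)c(Oc2cc(OC)c(Oc3cc(OC)c(Oc4cc(OC)c(OC)c(OC)c4N)c(OC)c3)c(OC)c2)c(OC)c1
F4 | step 8 | ring A–B–C–D arenediazonium tosylate (diazonium at ring D C6) | COc1cc(OC)c(Oc2cc(OC)c(Oc3cc(OC)c(Oc4cc(OC)c(OC)c(OC)c4[N+]#N)c(OC)c3)c(OC)c2)c(OC)c1.Cc1ccc(S(=O)(=O)[O-])cc1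
F5 | step 9 | 5-bromo-1,3-dimethoxy-2-(3,4,5-trimethoxyphenoxy)benzene (ring E–F bromide) | COc1cc(Oc2c(OC)cc(Br)cc2OC)cc(OC)c1OC
F6 | step 11 | ring A–B–C–D dimethyl boronate (boron at ring D C6) | COc1cc(OC)c(Oc2cc(OC)c(Oc3cc(OC)c(Oc4cc(OC)c(OC)c(OC)c4B(OC)OC)c(OC)c3)c(OC)c2)c(OC)c1
F7 | step 11 | ring A–B–C–D phenol (ring D C6 hydroxyl free) | COc1cc(OC)c(Oc2cc(OC)c(Oc3cc(OC)c(Oc4cc(OC)c(OC)c(OC)c4O)c(OC)c3)c(OC)c2)c(OC)c1
F8 | step 12 | pentadecaacetate of the target | CC(=O)Oc1cc(OC(C)=O)c(Oc2cc(OC(C)=O)c(Oc3cc(OC(C)=O)c(Oc4cc(OC(C)=O)c(OC(C)=O)c(OC(C)=O)c4Oc4cc(OC(C)=O)c(Oc5cc(OC(C)=O)c(OC(C)=O)c(OC(C)=O)c5)c(OC(C)=O)c4)c(OC(C)=O)c3)c(OC(C)=O)c2)c(OC(C)=O)c1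
A1 | alternative 1 | 2-(benzyloxy)-3-methoxy-5-(2,4,6-trimethoxyphenoxy)phenol (ring A–B phenol from the benzannulation) | COc1cc(OC)c(Oc2cc(O)c(OCc3ccccc3)c(OC)c2)c(OC)c1
A2 | alternative 1 | 2-(ethynyloxy)-1,3,5-trimethoxybenzene (ynol ether) | COc1cc(OC)c(OC#C)c(OC)c1
A3 | alternative 1 | (Z)-4-(benzyloxy)-1-diazo-3-methoxybut-3-en-2-one | CO/C(C(=O)C=[N+]=[N-])=C\OCc1ccccc1
A4 | alternative 2 | ring A–B–C–D phenol with ring D C6 hydroxyl free | COc1cc(OC)c(Oc2cc(OC)c(Oc3cc(OC)c(Oc4cc(OC)c(OC)c(OC)c4O)c(OC)c3)c(OC)c2)c(OC)c1
A5 | alternative 2 | racemic 2,3,4-trimethoxy-4-[(E)-2-(aryloxy)ethenyl]cyclobut-2-en-1-one, aryloxy being the oxygen of 7 | COC1=C(OC)C(OC)(/C=C/Oc2c(OC)cc(Oc3c(OC)cc(Oc4c(OC)cc(OC)cc4OC)cc3OC)cc2OC)C1=O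
A6 | alternative 3 | hexamer decaphenol with five methyl ethers left | COc1cc(O)c(Oc2cc(O)c(Oc3cc(O)c(Oc4cc(O)c(OC)c(O)c4Oc4cc(O)c(Oc5cc(OC)c(OC)c(OC)c5)c(O)c4)c(O)c3)c(O)c2)c(O)c1
A7 | alternative 3 | hexamer decaaldehyde (formyl in place of each hydroxyl of A6) | COc1cc(C=O)c(Oc2cc(C=O)c(Oc3cc(C=O)c(Oc4cc(C=O)c(OC)c(C=O)c4Oc4cc(C=O)c(Oc5cc(OC)c(OC)c(OC)c5)c(C=O)c4)c(C=O)c3)c(C=O)c2)c(C=O)c1
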